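**Numbering.** Carbons are numbered as in the germacranolide: Z olefin C1=C10 (methyl on C10), C2 carbinol, E olefin C4=C5 (methyl on C4), C6 lactone carbinol, C7 ring fusion, C8 acetoxy carbon, C9 methylene, C11 tertiary carbinol, C12 lactone carbonyl, C13 chloromethyl. Compounds are numbered 1–36 in the order of the steps; 36 is the target.

## The problem

1. Target 36 is a ten-membered carbocycle (C1–C10) with a Z-trisubstituted C1=C10 olefin and an E-trisubstituted C4=C5 olefin. It is trans-fused across C6–C7 to a γ-lactone (O6–C12) whose α-carbon C11 is a tertiary alcohol carrying the chloromethyl carbon C13; C2 bears a free allylic hydroxyl and C8 an acetate.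
2. Five stereocentres (2S,6R,7R,8R,11S) must be set. C7 and C11 can be made together in one aldol event, C8 can be relayed from C7 by Felkin addition, C6 is created when the ring closes, and C2 is insulated by the olefin and has to be brought in on its own.
3. The geometric crux is the Z olefin between two carbinols, because open-chain olefinations give trisubstituted olefins of this type mainly E.
4. The sensitive groups are the 1,5-diene in a medium ring (acid-promoted transannular cyclisation), the tertiary β-chloro alcohol (closes to a spiro-epoxide with base), and the acetate and lactone (acyl migration and translactonisation between O6 and O8, both γ to C12).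
5. For the same reason, any intermediate with a free O6 or O8 and an acyl C12 tends to lactonise, and the plan has to use this tendency.
6. The feature that makes the key step possible is that the C2 and C8 oxygens flank the C1=C10 olefin in a 1,5-relationship: one silicon atom across them puts C1 and C10 into an eight-membered ring, which can only hold a cis ring olefin.
7. O2 and O8 lie on opposite faces of the finished carbocycle, so a one-atom bridge between them would make the macrocycle an in,out-bridged bicyclo[5.3.3] system; the tether must therefore be removed before the ten-membered ring is closed.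

## Retrosynthesis

**36 ⇐ 35 ⇐ 34 ⇐ 33 (O6–C12 and C5–C6).** The last skeletal cuts are the lactone C–O bond and the C5–C6 bond. Cutting C5–C6, and not C6–C7 or C7–C8, keeps the contiguous centres C7, C8 and C11 in one chain. It also joins an sp2 carbon of fixed E geometry to an aldehyde carbon (Nozaki–Hiyama–Kishi type) and creates O6 only when the ring exists, so O6 can acylate only onto C12. The precursor is the open-chain iodo aldehyde 33, with C12 as an N-methoxy-N-methylamide, O8 already acetylated and O2 silylated. Ring closure gives 34, which lactonises to 35, and desilylation gives 36. The forward step must close a ten-membered ring at high dilution without touching amide, acetate or alkyl chloride, and must give 6R.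

**33 ⇐ 32 ⇐ 31 ⇐ 30 ⇐ 29 ⇐ 28 (differentiating O2 and O8).** No skeletal bond is cut here; the cuts are O8–acetyl, O2–silyl and the C6 oxidation level. O2 and O8 are both secondary alcohols once the tether is gone. The lactonising tendency of O8 is used to tell them apart: in lactone 28, O8 is acylated by C12 and only O2 is free, so silylation to 29 needs no selectivity. Reopening the lactone with the amine (30) and acetylating the freed O8 gives 31; PMB removal (32) and oxidation give 33. The neighbouring option, oxidising the allylic O2 to an enone and reducing it back, would destroy and re-create the C2 centre and put a Z-enone with an acidic skipped methylene into the sequence.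

**28 ⇐ 27 ⇐ 26 ⇐ 25 (C1=C10, key step).** The Z olefin is cut by ring-closing metathesis inside the silaketal 25. Wittig-type, cross-metathesis and carbometalation routes to this olefin either give E or need an organometallic β to oxygen. The tether uses only the two oxygens the target already has, makes the union intramolecular, and lets ring size dictate geometry. The precursor 25 is simply the two fragments joined through silicon. The forward reaction must close an eight-membered ring onto a 1,1-disubstituted olefin while leaving the vinyl iodide alone. The tether is cleaved immediately afterwards (26 → 27 → 28) for the topological reason given above.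

**25 ⇐ 24 + 22; 24 ⇐ 8 + 23 (Si–O bonds).** The mixed silaketal is made stepwise from dichlorosilane 23: first the C1–C5 alcohol 8 (giving chlorosilyl ether 24), then the C8 hydroxyl of 22. This needs the C8 hydroxyl free while C12 is an acyl group, which is achieved by holding C12 as the amide 22 and silylating at once.

**22 ⇐ 21 ⇐ 20 ⇐ 18 + 19 (C8–C9).** The methallyl carbinol is cut at C8–C9, back to aldehyde 18 and the methallyl nucleophile 19. The alternative aldol cut at C7–C8 would need an unstable β,γ-unsaturated aldehyde partner. The required 8R configuration is the Felkin product with C11 as the large group, so a chiral allylborane can be chosen to match the substrate. The hydroxy ester 20 lactonises to 21; this is accepted as a storage form, and the lactone is opened to amide 22 only when the C8 hydroxyl is needed.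

**18 ⇐ 17 ⇐ 16 ⇐ 13 + 15 (C7–C11).** C7 and C11 are cut together as an aldol bond between ketene thioacetal 13 and keto ester 15. Oxygenating a lactone enolate or α-methylene lactone of the 21 skeleton instead would deliver oxygen anti to the C7 substituent, which is the wrong C11 epimer. A catalytic anti-selective pyruvate aldol sets both centres in one step, and because 15 already carries the chloride, no late chlorination is needed. The thioester of 17 is the direct precursor of aldehyde 18.

**13 ⇐ 12 ⇐ 11 ⇐ 9 + 10; 15 ⇐ 14.** The donor comes from conjugate addition of alcohol 9 to acrylate 10, ester-to-thioester exchange and silylation; the acceptor comes from bromide 14 by halide exchange.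

**8 ⇐ 7 ⇐ 6 ⇐ 5 ⇐ 4 ⇐ 3 ⇐ 1 + 2.** The C2 centre is taken from the chiral pool (epoxide 1) and not from an asymmetric addition to a volatile enal, at the cost of two steps. Acetylide 2 opens 1 (C3–C4 bond), a sulfonium ylide turns the chlorohydrin 3 via epoxide 4 into the vinyl carbinol 5 (C1), and desilylation gives 6. Carboalumination–iodination (via 7) then installs the C4 methyl and the C5 iodide with E geometry in 8.

## Roads not taken

**Alternative 1:** [2,3]-Wittig ring contraction; the cut is C6–C7.
- Forward step: an alkyllithium base deprotonates the ether methylene that becomes C6 in a thirteen-membered precursor. The carbanion adds to C7 through a five-membered transition state, contracting the ring to the ten-membered dienol A1, with O6 freed and C11=C13 left as an exocyclic methylene.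
- Merits: the medium ring is reached from a larger, less strained ring, and C6 and C7 are set together in one ordered event. In that respect it is better than the chosen plan, where C6 is set in step 20 with uncertain induction.
- Weak points: the precursor of A1 already contains the Z olefin, so that problem is only moved. It has two allylic α-oxy methylenes that can be lithiated, and [1,2]-shift competes. After the contraction, C11 must still become a configured tertiary alcohol and C12 must be oxidised from the alcohol level, in the presence of two more electron-rich ring olefins.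
- Comparison: the chosen plan sets against this that C11, its chloride and the C12 oxidation level are fixed in step 9 before any ring exists, and that the Z olefin has a ring-size guarantee.

**Alternative 2:** anionic oxy-Cope ring expansion; the cuts are C2–C3 (formed) and C5–C10 (broken).
- Forward step: the potassium alkoxide of a lactone-fused divinylcyclohexanol rearranges, and the enolate is trapped to give the enol triflate A2.
- Merits: one step makes the ten-membered ring, both olefins and the C2 centre, with C6, C7 and C8 set beforehand on a six-membered ring. In bond-forming power it is better than the chosen plan.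
- Weak points: the precursor of A2 is itself a long synthesis. The strongly basic conditions meet a lactone and a β-oxygenated quaternary centre. The C10 methyl must then be brought in by coupling a hindered enol triflate. The Z geometry and the C2 configuration both depend on one transition-state geometry, with no independent handle if it goes the wrong way.
- Comparison: the chosen plan offers independent control of each element and keeps the base-labile C11/C13 unit away from strong base.

**Alternative 3:** chromium-mediated allylation macrocyclisation; the cut is C7–C8.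
- Forward step: a divalent chromium salt turns a 2-(bromomethyl)enoate into an allylchromium that adds through C7 to a tethered C8 aldehyde, giving A3 with a free C8 hydroxyl and the C7 acrylate.
- Merits: this is the best-precedented way to close germacranolide rings. It is stereoconvergent in the allyl halide, sets C7 and C8 in the closure, and frees O8 alone for direct acetylation. It is probably shorter, and its ring closure is better precedented than step 20 here.
- Weak points: C11 must be oxygenated afterwards on the conjugated exocyclic methylene (cis to H7) under nucleophilic, basic conditions, in a macrocycle that carries an acetate and a translactonisable O8, and then opened with chloride. The Z olefin must be made in the linear precursor by other means.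
- Comparison: the chosen plan sets against this the early, catalyst-controlled C11 centre with chlorine already in place, and the tether solution for the Z olefin.

Key step: step 14

Assumption: with Sn(OTf)2 the Ph-pybox ligand is taken to deliver ketene acetal 13 to keto ester 15 with high facial selectivity, the required re face being chosen by the ligand enantiomer.

## Steps

Step 1
Reactants: 1 (S)-epichlorohydrin; 2 trimethylsilylacetylene
Product: 3 (2S)-1-chloro-5-(trimethylsilyl)pent-4-yn-2-ol
Conditions: 2, n-BuLi, THF, −78 °C; BF3·OEt2; then 1, −78 °C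
Reagents that add atoms: none
Why: BF3-promoted opening of a terminal epoxide by a lithium acetylide (Yamaguchi conditions) occurs at the unsubstituted ring carbon, so the stereocentre of 1 is untouched and becomes C2 of the target.

Step 2
Reactants: 3 (2S)-1-chloro-5-(trimethylsilyl)pent-4-yn-2-ol
Product: 5 (3S)-6-(trimethylsilyl)hex-1-en-5-yn-3-ol, via epoxide 4 (not isolated)
Conditions: Me3SI (3.5 equiv), n-BuLi (3.4 equiv), THF, −20 °C to rt
Reagents that add atoms: trimethylsulfonium iodide, C[S+](C)C.[I-]
Why: Dimethylsulfonium methylide first closes the chlorohydrin to epoxide 4, then opens it at the terminal carbon; the resulting β-oxido sulfonium salt is deprotonated and eliminates Me2S (one-carbon homologation of an epoxide to an allylic alcohol). The carbinol carbon is never a reacting centre.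

Step 3
Reactants: 5 (3S)-6-(trimethylsilyl)hex-1-en-5-yn-3-ol
Product: 6 (3S)-hex-1-en-5-yn-3-ol
Conditions: K2CO3, MeOH, rt
Reagents that add atoms: none
Why: Base-catalysed methanolysis of the alkynyl C–Si bond frees the terminal alkyne needed for carbometalation.

Step 4
Reactants: 6 (3S)-hex-1-en-5-yn-3-ol
Product: 8 (3S,5E)-6-iodo-5-methylhexa-1,5-dien-3-ol, via alkenylalane 7 (not isolated)
Conditions: AlMe3 (3 equiv), Cp2ZrCl2 (0.25 equiv), CH2Cl2, 0 °C to rt; then I2, THF, −30 to 0 °C
Reagents that add atoms: trimethylaluminium, C[Al](C)C; iodine, II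
Why: Negishi zirconium-catalysed carboalumination adds methyl and aluminium syn across the terminal alkyne with aluminium on the terminal carbon, and iodinolysis with retention gives the E vinyl iodide. The hydroxyl is carried as its aluminium alkoxide and the monosubstituted olefin is not carbometalated under these conditions.

Step 5
Reactants: 9 4-methoxybenzyl alcohol; 10 methyl acrylate
Product: 11 methyl 3-[(4-methoxyphenyl)methoxy]propanoate
Conditions: NaH (0.1 equiv), THF, 0 °C to rt
Reagents that add atoms: none
Why: Alkoxide-catalysed oxa-Michael addition of a benzylic alcohol to an acrylate.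

Step 6
Reactants: 11 methyl 3-[(4-methoxyphenyl)methoxy]propanoate
Product: 12 S-ethyl 3-[(4-methoxyphenyl)methoxy]propanethioate
Conditions: AlMe3, EtSH, CH2Cl2, 0 °C to rt
Reagents that add atoms: ethanethiol, CCS
Why: The aluminium thiolate Me2AlSEt converts methyl esters directly into S-ethyl thioesters; the thioester is needed both for the aldol donor and for the later reduction to the aldehyde.

Step 7
Reactants: 12 S-ethyl 3-[(4-methoxyphenyl)methoxy]propanethioate
Product: 13 trimethyl{[(1Z)-1-(ethylsulfanyl)-3-[(4-methoxyphenyl)methoxy]prop-1-en-1-yl]oxy}silane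
Conditions: LiN(iPr)2, Me3SiCl, THF, −78 °C (internal quench)
Reagents that add atoms: chlorotrimethylsilane, C[Si](C)(C)Cl
Why: Kinetic enolisation of the thioester in the presence of the silyl chloride gives mainly the Z ketene thioacetal. Trapping at −78 °C is faster than β-elimination of the PMB-oxide.

Step 8
Reactants: 14 ethyl bromopyruvate
Product: 15 ethyl 3-chloro-2-oxopropanoate
Conditions: LiCl (5 equiv), DMF, rt; distillation
Reagents that add atoms: lithium chloride, [Li+].[Cl-]
Why: Halide exchange at an α-keto CH2–Br is fast, and excess soluble chloride drives it to the stronger C–Cl bond. The chloride then stays in place as C13–Cl to the end.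

Step 9
Reactants: 13 trimethyl{[(1Z)-1-(ethylsulfanyl)-3-[(4-methoxyphenyl)methoxy]prop-1-en-1-yl]oxy}silane; 15 ethyl 3-chloro-2-oxopropanoate
Product: 17 ethyl (2S,3R)-2-(chloromethyl)-4-(ethylsulfanyl)-2-hydroxy-3-{[(4-methoxyphenyl)methoxy]methyl}-4-oxobutanoate, via silyl ether 16 (not isolated)
Conditions: Sn(OTf)2 (10 mol %), Ph-pybox (12 mol %, the enantiomer that delivers 17), CH2Cl2, −78 °C; then 1 M HCl, THF, 0 °C
Reagents that add atoms: none
Why: Catalytic enantioselective Mukaiyama aldol addition to an α-keto ester held as a bidentate chelate on a C2-symmetric divalent tin Lewis acid; this catalyst class is known to give anti adducts from substituted ketene thioacetals and pyruvate esters. The ligand fixes the ketone face (re face, giving C11) and the open transition state places the alkoxymethyl group anti to the new hydroxyl (C7). Acidic work-up removes the transferred silyl group.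

Step 10
Reactants: 17 ethyl (2S,3R)-2-(chloromethyl)-4-(ethylsulfanyl)-2-hydroxy-3-{[(4-methoxyphenyl)methoxy]methyl}-4-oxobutanoate
Product: 18 ethyl (2S,3R)-2-(chloromethyl)-3-formyl-2-hydroxy-4-[(4-methoxyphenyl)methoxy]butanoate
Conditions: Et3SiH, Pd/C (10 %), acetone, rt; used crude
Reagents that add atoms: none
Why: Fukuyama reduction takes the thioester to the aldehyde under neutral conditions, so the epimerisable C7 centre and the β-hydroxy aldehyde are not exposed to base. No olefin is present yet, and the ethyl ester, PMB ether and alkyl chloride are inert.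

Step 11
Reactants: 18 ethyl (2S,3R)-2-(chloromethyl)-3-formyl-2-hydroxy-4-[(4-methoxyphenyl)methoxy]butanoate; 19 2-methylallylmagnesium chloride
Product: 21 (3S,4S,5R)-3-(chloromethyl)-3-hydroxy-4-{[(4-methoxyphenyl)methoxy]methyl}-5-(2-methylprop-2-en-1-yl)oxolan-2-one, via hydroxy ester 20 (not isolated)
Conditions: (+)-Ipc2BOMe, 19, Et2O, −78 °C to rt; then 18, −78 °C; NaBO3·4H2O, THF/H2O, rt; PPTS, CH2Cl2, rt
Reagents that add atoms: none
Why: Brown methallylboration through a closed chair transition state; the borane from (+)-Ipc2BOMe (the (−)-α-pinene series) attacks the re face of the aldehyde. This is also the Felkin face with C11 as the large group, so reagent and substrate are matched and give 8R. The γ-hydroxy ester 20 closes to the lactone, which protects O8 and C12 together; non-basic perborate work-up spares the chlorohydrin.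

Step 12
Reactants: 21 (3S,4S,5R)-3-(chloromethyl)-3-hydroxy-4-{[(4-methoxyphenyl)methoxy]methyl}-5-(2-methylprop-2-en-1-yl)oxolan-2-one
Product: 22 (2S,3S,4R)-2-(chloromethyl)-2,4-dihydroxy-N-methoxy-3-{[(4-methoxyphenyl)methoxy]methyl}-N,6-dimethylhept-6-enamide
Conditions: Me(MeO)NH·HCl, AlMe3, CH2Cl2, 0 °C to rt; aq. KNa tartrate; used crude at once
Reagents that add atoms: N,O-dimethylhydroxylamine hydrochloride, CNOC.Cl
Why: Aluminium amide aminolysis of a γ-lactone to the γ-hydroxy Weinreb amide (Weinreb lactone opening) frees the C8 hydroxyl for the tether. The amide is silylated immediately because it recloses under acid.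

Step 13
Reactants: 8 (3S,5E)-6-iodo-5-methylhexa-1,5-dien-3-ol; 23 dichlorodi(propan-2-yl)silane; 22 (2S,3S,4R)-2-(chloromethyl)-2,4-dihydroxy-N-methoxy-3-{[(4-methoxyphenyl)methoxy]methyl}-N,6-dimethylhept-6-enamide
Product: 25 (2S,3S,4R)-2-(chloromethyl)-2-hydroxy-4-[({[(3S,5E)-6-iodo-5-methylhexa-1,5-dien-3-yl]oxy}di(propan-2-yl)silyl)oxy]-N-methoxy-3-{[(4-methoxyphenyl)methoxy]methyl}-N,6-dimethylhept-6-enamide, via chlorosilyl ether 24 (not isolated)
Conditions: 8, 23 (3 equiv), imidazole, CH2Cl2, 0 °C; excess 23 removed under vacuum; then 22, imidazole, DMF, rt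
Reagents that add atoms: none
Why: Stepwise silylation of two secondary alcohols with a dichlorosilane is the standard way to mixed silaketals for tethered metathesis. The monochloride 24 has only one Si–Cl bond left and is too hindered to silylate the tertiary C11 hydroxyl.

Step 14
Reactants: 25 (2S,3S,4R)-2-(chloromethyl)-2-hydroxy-4-[({[(3S,5E)-6-iodo-5-methylhexa-1,5-dien-3-yl]oxy}di(propan-2-yl)silyl)oxy]-N-methoxy-3-{[(4-methoxyphenyl)methoxy]methyl}-N,6-dimethylhept-6-enamide
Product: 26 (2S,3S)-2-(chloromethyl)-2-hydroxy-3-{(4S,5Z,8R)-4-[(2E)-3-iodo-2-methylprop-2-en-1-yl]-6-methyl-2,2-di(propan-2-yl)-1,3-dioxa-2-silacyclooct-5-en-8-yl}-N-methoxy-4-[(4-methoxyphenyl)methoxy]-N-methylbutanamide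
Conditions: second-generation Grubbs catalyst (15 mol %), toluene (0.003 M), 80 °C, argon purge
Reagents that add atoms: none
Why: The ruthenium carbene loads on the monosubstituted C1 vinyl group; the resulting alkylidene adds across the tethered 1,1-disubstituted C10 olefin to a ruthenacyclobutane, whose cycloreversion forms C1=C10 and releases the methylidene, ethylene being purged. The closest known reaction type is temporary silicon-tethered ring-closing metathesis of bis-alkoxysilanes to seven- and eight-membered cyclic silaketals containing Z-trisubstituted olefins. The one ring closed is the eight-membered 1,3-dioxa-2-silacyclooct-5-ene (O2, Si, O8, C8, C9, C10, C1, C2), closed by olefin metathesis between the two chain termini. No stereocentre is formed; the olefin must be Z because an eight-membered ring cannot hold a trans double bond. The step needs chemoselectivity over the vinyl iodide, which is trisubstituted and halogenated and therefore a poor partner for the carbene, and over intermolecular dimerisation, which is suppressed by the tether and high dilution. The two isopropyl groups on silicon favour the folded conformer and keep the silaketal stable to chromatography. The Weinreb amide, the tertiary alcohol, the PMB ether and the four existing stereocentres are not involved.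

Step 15
Reactants: 26 (2S,3S)-2-(chloromethyl)-2-hydroxy-3-{(4S,5Z,8R)-4-[(2E)-3-iodo-2-methylprop-2-en-1-yl]-6-methyl-2,2-di(propan-2-yl)-1,3-dioxa-2-silacyclooct-5-en-8-yl}-N-methoxy-4-[(4-methoxyphenyl)methoxy]-N-methylbutanamide
Product: 28 (3S,4S,5R)-3-(chloromethyl)-3-hydroxy-5-[(2Z,4S,6E)-4-hydroxy-7-iodo-2,6-dimethylhepta-2,6-dien-1-yl]-4-{[(4-methoxyphenyl)methoxy]methyl}oxolan-2-one, via diol amide 27 (not isolated)
Conditions: HF·pyridine, pyridine, THF, 0 °C to rt; then PPTS, CH2Cl2, rt
Reagents that add atoms: none
Why: Fluoride cleaves both Si–O bonds of the silaketal; under mild acid the freed γ-hydroxy amide recloses to the lactone (lactonisation with loss of the amine). This leaves O8 acylated and O2 as the only free secondary hydroxyl, so the two carbinols are differentiated without any selectivity question.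

Step 16
Reactants: 28 (3S,4S,5R)-3-(chloromethyl)-3-hydroxy-5-[(2Z,4S,6E)-4-hydroxy-7-iodo-2,6-dimethylhepta-2,6-dien-1-yl]-4-{[(4-methoxyphenyl)methoxy]methyl}oxolan-2-one
Product: 29 O2-tert-butyldimethylsilyl ether of lactone 28
Conditions: TBSCl, imidazole, DMF, 0 °C to rt
Reagents that add atoms: tert-butyl(chloro)dimethylsilane, CC(C)(C)[Si](C)(C)Cl
Why: Standard silylation of the only unhindered hydroxyl; the tertiary α-hydroxy lactone is not silylated under these conditions.

Step 17
Reactants: 29 O2-tert-butyldimethylsilyl ether of lactone 28
Product: 31 open-chain O8-acetate O2-TBS ether C6-PMB ether C12 N-methoxy-N-methylamide (2S,7S,8R,11S), via hydroxy amide 30 (not isolated)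
Conditions: Me(MeO)NH·HCl, AlMe3, CH2Cl2, 0 °C; aq. KNa tartrate; then Ac2O, pyridine, DMAP (cat.), CH2Cl2, 0 °C
Reagents that add atoms: N,O-dimethylhydroxylamine hydrochloride, CNOC.Cl; acetic anhydride, CC(=O)OC(C)=O
Why: The lactone is reopened as in step 12 and the crude γ-hydroxy amide is acetylated at once at the secondary C8 hydroxyl; the tertiary C11 hydroxyl is not acylated at 0 °C. With O8 capped by its final acetate, only O6 can later lactonise onto C12.

Step 18
Reactants: 31 open-chain O8-acetate O2-TBS ether C6-PMB ether C12 N-methoxy-N-methylamide (2S,7S,8R,11S)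
Product: 32 C6 primary alcohol corresponding to 31
Conditions: DDQ, CH2Cl2/pH 7 phosphate buffer, 0 °C; used at once
Reagents that add atoms: none
Why: Oxidative cleavage of the PMB ether; the allylic silyl ether, vinyl iodide and trisubstituted olefins are not oxidised. Buffering and immediate use limit lactonisation of the primary γ-hydroxy amide.

Step 19
Reactants: 32 C6 primary alcohol corresponding to 31
Product: 33 C6 aldehyde (iodo aldehyde; 2S,7S,8R,11S)
Conditions: Dess–Martin periodinane, NaHCO3, CH2Cl2, 0 °C
Reagents that add atoms: none
Why: Dess–Martin oxidation is neutral and fast, so C7 is not epimerised and the β-acetate is not eliminated.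

Step 20
Reactants: 33 C6 aldehyde (iodo aldehyde; 2S,7S,8R,11S)
Product: 35 O2-tert-butyldimethylsilyl ether of the target (2S,6R,7R,8R,11S), via macrocyclic hydroxy amide 34 (not isolated)
Conditions: CrCl2 (10 equiv), NiCl2 (0.1 equiv), DMSO/THF, rt, slow addition of 33 to 0.002 M; work-up; then PPTS, CH2Cl2, 35 °C
Reagents that add atoms: none
Why: Nozaki–Hiyama–Kishi reaction: zerovalent nickel inserts into the C–I bond, transmetalation gives the trivalent alkenylchromium, and this adds only to the aldehyde with retention of the E geometry, closing the ten-membered ring. C6 is set in the ring-closing transition state; 6R is expected from the arrangement with C5 anti to the bulky C11 substituent and the chromium-bound oxygen pointing away from the ring (anti to C7–C8). The 6R alcohol then lactonises onto the Weinreb amide to the trans-fused lactone, and the C6 epimer is removed at this stage.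

Step 21
Reactants: 35 O2-tert-butyldimethylsilyl ether of the target (2S,6R,7R,8R,11S)
Product: 36 target: (2S,6R,7R,8R,11S)-8-acetoxy-13-chloro-2,11-dihydroxygermacra-1(10)Z,4E-dien-12,6-olide
Conditions: HF·pyridine, pyridine, THF, 0 °C to rt
Reagents that add atoms: none
Why: Buffered acidic fluoride removes the allylic silyl ether without base, so the chlorohydrin does not close to the epoxide and neither acetate migration nor translactonisation is triggered.

## Compound list

1 | (S)-epichlorohydrin | ClC[C@@H]1CO1 | starting material
2 | trimethylsilylacetylene | C#C[Si](C)(C)C | starting material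
3 | (2S)-1-chloro-5-(trimethylsilyl)pent-4-yn-2-ol | ClC[C@@H](O)CC#C[Si](C)(C)C | intermediate
4 | (2S)-2-[3-(trimethylsilyl)prop-2-yn-1-yl]oxirane (not isolated) | C[Si](C)(C)C#CC[C@H]1CO1 | intermediate
5 | (3S)-6-(trimethylsilyl)hex-1-en-5-yn-3-ol | C=C[C@@H](O)CC#C[Si](C)(C)C | intermediate
6 | (3S)-hex-1-en-5-yn-3-ol | C=C[C@@H](O)CC#C | intermediate
7 | dimethyl{(1E,4S)-4-[(dimethylalumanyl)oxy]-2-methylhexa-1,5-dien-1-yl}alumane (not isolated) | C=C[C@@H](O[Al](C)C)C/C(C)=C/[Al](C)C | intermediate
8 | (3S,5E)-6-iodo-5-methylhexa-1,5-dien-3-ol (C1–C5 fragment) | C=C[C@@H](O)C/C(C)=C/I | intermediate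
9 | 4-methoxybenzyl alcohol | COc1ccc(CO)cc1 | starting material
10 | methyl acrylate | C=CC(=O)OC | starting material
11 | methyl 3-[(4-methoxyphenyl)methoxy]propanoate | COC(=O)CCOCc1ccc(OC)cc1 | intermediate
12 | S-ethyl 3-[(4-methoxyphenyl)methoxy]propanethioate | CCSC(=O)CCOCc1ccc(OC)cc1 | intermediate
13 | trimethyl{[(1Z)-1-(ethylsulfanyl)-3-[(4-methoxyphenyl)methoxy]prop-1-en-1-yl]oxy}silane | CCS/C(O[Si](C)(C)C)=C\COCc1ccc(OC)cc1 | intermediate
14 | ethyl bromopyruvate | CCOC(=O)C(=O)CBr | starting material
15 | ethyl 3-chloro-2-oxopropanoate | CCOC(=O)C(=O)CCl | intermediate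
16 | ethyl (2S,3R)-2-(chloromethyl)-4-(ethylsulfanyl)-3-{[(4-methoxyphenyl)methoxy]methyl}-4-oxo-2-[(trimethylsilyl)oxy]butanoate (not isolated) | CCSC(=O)[C@H](COCc1ccc(OC)cc1)[C@@](O[Si](C)(C)C)(CCl)C(=O)OCC | intermediate
17 | ethyl (2S,3R)-2-(chloromethyl)-4-(ethylsulfanyl)-2-hydroxy-3-{[(4-methoxyphenyl)methoxy]methyl}-4-oxobutanoate | CCSC(=O)[C@H](COCc1ccc(OC)cc1)[C@@](O)(CCl)C(=O)OCC | intermediate
18 | ethyl (2S,3R)-2-(chloromethyl)-3-formyl-2-hydroxy-4-[(4-methoxyphenyl)methoxy]butanoate | O=C[C@H](COCc1ccc(OC)cc1)[C@@](O)(CCl)C(=O)OCC | intermediate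
19 | 2-methylallylmagnesium chloride | C=C(C)C[Mg]Cl | starting material
20 | ethyl (2S,3S,4R)-2-(chloromethyl)-2,4-dihydroxy-3-{[(4-methoxyphenyl)methoxy]methyl}-6-methylhept-6-enoate (not isolated) | C=C(C)C[C@@H](O)[C@H](COCc1ccc(OC)cc1)[C@@](O)(CCl)C(=O)OCC | intermediate
21 | (3S,4S,5R)-3-(chloromethyl)-3-hydroxy-4-{[(4-methoxyphenyl)methoxy]methyl}-5-(2-methylprop-2-en-1-yl)oxolan-2-one | C=C(C)C[C@H]1OC(=O)[C@](O)(CCl)[C@H]1COCc2ccc(OC)cc2 | intermediate
22 | (2S,3S,4R)-2-(chloromethyl)-2,4-dihydroxy-N-methoxy-3-{[(4-methoxyphenyl)methoxy]methyl}-N,6-dimethylhept-6-enamide (C6–C13 fragment) | C=C(C)C[C@@H](O)[C@H](COCc1ccc(OC)cc1)[C@@](O)(CCl)C(=O)N(C)OC | intermediate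
23 | dichlorodi(propan-2-yl)silane | CC(C)[Si](Cl)(Cl)C(C)C | starting material
24 | chloro{[(3S,5E)-6-iodo-5-methylhexa-1,5-dien-3-yl]oxy}di(propan-2-yl)silane (not isolated) | C=C[C@H](C/C(C)=C/I)O[Si](Cl)(C(C)C)C(C)C | intermediate
25 | mixed diisopropylsilaketal of 8 (through O2) and 22 (through O8); 2S,7S,8R,11S | C=C[C@H](C/C(C)=C/I)O[Si](C(C)C)(C(C)C)O[C@H](CC(C)=C)[C@H](COCc1ccc(OC)cc1)[C@@](O)(CCl)C(=O)N(C)OC | intermediate
26 | eight-membered cyclic silaketal (1,3-dioxa-2-silacyclooct-5-ene: O2, Si(iPr)2, O8, C8, C9, C10, C1, C2) with Z C1=C10; (E)-3-iodo-2-methylallyl on C2; CH(CH2OPMB)–C(OH)(CH2Cl)–C(O)N(OMe)Me chain on C8; 2S,7S,8R,11S | C/C1=C/[C@H](C/C(C)=C/I)O[Si](C(C)C)(C(C)C)O[C@H](C1)[C@H](COCc2ccc(OC)cc2)[C@@](O)(CCl)C(=O)N(C)OC | intermediate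
27 | open-chain O2,O8-diol N-methoxy-N-methylamide (not isolated); 2S,7S,8R,11S | O[C@H](C/C(C)=C\[C@@H](O)C/C(C)=C/I)[C@H](COCc1ccc(OC)cc1)[C@@](O)(CCl)C(=O)N(C)OC | intermediate
28 | (3S,4S,5R)-3-(chloromethyl)-3-hydroxy-5-[(2Z,4S,6E)-4-hydroxy-7-iodo-2,6-dimethylhepta-2,6-dien-1-yl]-4-{[(4-methoxyphenyl)methoxy]methyl}oxolan-2-one | C/C(=C/[C@@H](O)C/C(C)=C/I)C[C@H]1OC(=O)[C@](O)(CCl)[C@H]1COCc2ccc(OC)cc2 | intermediate
29 | O2-tert-butyldimethylsilyl ether of lactone 28 | C/C(=C/[C@@H](O[Si](C)(C)C(C)(C)C)C/C(C)=C/I)C[C@H]1OC(=O)[C@](O)(CCl)[C@H]1COCc2ccc(OC)cc2 | intermediate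
30 | open-chain O8-hydroxy O2-TBS ether N-methoxy-N-methylamide (not isolated); 2S,7S,8R,11S | O[C@H](C/C(C)=C\[C@@H](O[Si](C)(C)C(C)(C)C)C/C(C)=C/I)[C@H](COCc1ccc(OC)cc1)[C@@](O)(CCl)C(=O)N(C)OC | intermediate
31 | open-chain O8-acetate O2-TBS ether C6-PMB ether C12 N-methoxy-N-methylamide; 2S,7S,8R,11S | CC(=O)O[C@H](C/C(C)=C\[C@@H](O[Si](C)(C)C(C)(C)C)C/C(C)=C/I)[C@H](COCc1ccc(OC)cc1)[C@@](O)(CCl)C(=O)N(C)OC | intermediate
32 | C6 primary alcohol corresponding to 31; 2S,7S,8R,11S | CC(=O)O[C@H](C/C(C)=C\[C@@H](O[Si](C)(C)C(C)(C)C)C/C(C)=C/I)[C@H](CO)[C@@](O)(CCl)C(=O)N(C)OC | intermediate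
33 | C6 aldehyde (iodo aldehyde for ring closure); 2S,7S,8R,11S | CC(=O)O[C@H](C/C(C)=C\[C@@H](O[Si](C)(C)C(C)(C)C)C/C(C)=C/I)[C@H](C=O)[C@@](O)(CCl)C(=O)N(C)OC | intermediate
34 | ten-membered C6 alcohol with C12 N-methoxy-N-methylamide (not isolated); 2S,6R,7S,8R,11S | CC(=O)O[C@@H]1C/C(C)=C\[C@@H](O[Si](C)(C)C(C)(C)C)C/C(C)=C/[C@@H](O)[C@@H]1[C@@](O)(CCl)C(=O)N(C)OC | intermediate
35 | O2-tert-butyldimethylsilyl ether of the target; 2S,6R,7R,8R,11S | CC(=O)O[C@@H]1C/C(C)=C\[C@@H](O[Si](C)(C)C(C)(C)C)C/C(C)=C/[C@H]2OC(=O)[C@](O)(CCl)[C@@H]21 | intermediate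
36 | (2S,6R,7R,8R,11S)-8-acetoxy-13-chloro-2,11-dihydroxygermacra-1(10)Z,4E-dien-12,6-olide (CNP0360028.4) | CC(=O)O[C@@H]1C/C(C)=C\[C@@H](O)C/C(C)=C/[C@H]2OC(=O)[C@](O)(CCl)[C@@H]21 | target

## Step count and risk

Total: 21 steps. Longest linear sequence: 16 steps (steps 5, 6, 7, 9–21, from 9 and 10). The C1–C5 branch is four steps to 8 (13 steps to 36) and the keto ester branch one step to 15.

**Step 14 (key step).**
- Most likely failure: the alkylidene formed at C1 does not engage the hindered 1,1-disubstituted olefin in the eight-membered closure, and the substrate is consumed by intermolecular dimerisation through the vinyl groups or by olefin migration.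
- Fallback (relay ring-closing metathesis, which delivers the catalyst to C10; sets out from 18, returns at 26):
  - In place of step 11, aldehyde 18 is allylated with excess racemic pinacol (2-methylocta-1,7-dien-3-yl)boronate F1, made in one pot by Matteson homologation of isopropenylboronic acid pinacol ester with LiCHCl2 and pent-4-enylmagnesium bromide.
  - Allylboration through the CH2 terminus on the Felkin face (the matched boronate enantiomer reacting faster) and lactonisation give relay lactone F2, in which the C10 olefin carries a pent-4-enyl chain of immaterial geometry.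
  - Opening as in step 12 gives relay hydroxy amide F3, and silylation with 24 as in step 13 gives relay silaketal F4.
  - The second-generation Grubbs catalyst then loads on the unhindered terminal olefin, expels cyclopentene, and arrives on C10 as the alkylidene, which closes onto the C1 vinyl group to the same cyclic silaketal 26.

**Step 9.**
- Most likely failure: a poor anti/syn ratio or low enantioselectivity, because the alkoxymethyl-substituted ketene acetal and the chlorinated keto ester lie outside the substrate range shown for the tin catalyst (competing coordination of the ether oxygen, mixed ketene acetal geometry). Moderate erosion is removed at lactone 21, where the minor isomers become separable diastereomers.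
- Fallback (copper-catalysed syn aldol with the roles of the two carbonyl carbons exchanged; sets out from 13 and 15, returns at 22):
  - Cu(OTf)2 with (S,S)-t-Bu-box (divalent copper; its documented sense with pyruvate esters is the one needed) gives syn adduct F5. Here the thioester carbon plays C6 and the PMB-oxymethyl carbon plays C8, which is the required C7/C11 relationship.
  - DDQ removes the PMB group and the primary alcohol closes onto the ethyl ester to thioester lactone F6.
  - NaBH4 in EtOH at 0 °C reduces the thioester to hydroxymethyl lactone F7. F7 is kept neutral and protected at once with 4-methoxybenzyl trichloroacetimidate/PPTS as PMB ether lactone F8, because acyl migration between the two hydroxymethyl arms would scramble C7.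
  - Opening with Me(MeO)NH·HCl/AlMe3 gives primary hydroxy amide F9, Dess–Martin oxidation gives aldehyde amide F10, and methallylboration as in step 11 gives 22 directly.

**Step 19 (with step 18).**
- Most likely failure: the primary γ-hydroxy amide 32 lactonises onto C12 with loss of the amine before it is oxidised, or the acetate migrates from O8 to O6.
- Fallback (the free alcohol is never placed next to the amide; sets out from 29, returns at 33):
  - DDQ is applied at the lactone stage to give primary alcohol lactone F11, which is silylated with Et3SiCl/imidazole to triethylsilyl ether F12.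
  - Opening as in step 17 gives hydroxy amide F13 (not isolated) and acetylation gives acetate F14.
  - Swern oxidation ((COCl)2, DMSO, iPr2NEt, −78 °C) converts the primary triethylsilyl ether directly into aldehyde 33, with the secondary TBS ether untouched.

**Step 20.**
- Most likely failure: poor facial selectivity at C6 (the open-chain Felkin preference with C11 as the large group would favour 6S), or protodeiodination and oligomerisation competing with the slow ten-membered closure.
- Fallback (C6 set by reagent-controlled reduction instead of by the C–C bond formation; sets out from 33, returns at 34):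
  - The 6S alcohol F15 from the same ring closure (or the epimer mixture) is oxidised with Dess–Martin periodinane to macrocyclic enone F16, kept free of base because of the β-acetate.
  - Reduction with 2-methyl-CBS-oxazaborolidine of the required handedness and catecholborane at −78 °C, with the branched C7 substituent acting as the larger group, should give the 6R alcohol 34, which is lactonised as in step 20.

## Further compounds

F1 | step 14 | racemic 4,4,5,5-tetramethyl-2-(2-methylocta-1,7-dien-3-yl)-1,3,2-dioxaborolane | C=C(C)C(CCCC=C)B1OC(C)(C)C(C)(C)O1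
F2 | step 14 | relay lactone: (3S,4S,5R)-3-(chloromethyl)-3-hydroxy-4-{[(4-methoxyphenyl)methoxy]methyl}-5-(2-methylocta-2,7-dien-1-yl)oxolan-2-one | C=CCCCC=C(C)C[C@H]1OC(=O)[C@](O)(CCl)[C@H]1COCc2ccc(OC)cc2
F3 | step 14 | relay hydroxy amide: (2S,3S,4R)-2-(chloromethyl)-2,4-dihydroxy-N-methoxy-3-{[(4-methoxyphenyl)methoxy]methyl}-N,6-dimethyldodeca-6,11-dienamide | C=CCCCC=C(C)C[C@@H](O)[C@H](COCc1ccc(OC)cc1)[C@@](O)(CCl)C(=O)N(C)OC
F4 | step 14 | relay silaketal: diisopropylsilaketal of 8 (through O2) and F3 (through O8) | C=C[C@H](C/C(C)=C/I)O[Si](C(C)C)(C(C)C)O[C@H](CC(C)=CCCCC=C)[C@H](COCc1ccc(OC)cc1)[C@@](O)(CCl)C(=O)N(C)OC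
F5 | step 9 | syn adduct: ethyl (2S,3S)-2-(chloromethyl)-4-(ethylsulfanyl)-2-hydroxy-3-{[(4-methoxyphenyl)methoxy]methyl}-4-oxobutanoate | CCSC(=O)[C@@H](COCc1ccc(OC)cc1)[C@@](O)(CCl)C(=O)OCC
F6 | step 9 | thioester lactone: S-ethyl 4-(chloromethyl)-4-hydroxy-5-oxooxolane-3-carbothioate | CCSC(=O)[C@H]1COC(=O)[C@]1(O)CCl
F7 | step 9 | hydroxymethyl lactone: 3-(chloromethyl)-3-hydroxy-4-(hydroxymethyl)oxolan-2-one | OC[C@H]1COC(=O)[C@]1(O)CCl
F8 | step 9 | PMB ether lactone: 3-(chloromethyl)-3-hydroxy-4-{[(4-methoxyphenyl)methoxy]methyl}oxolan-2-one | COc1ccc(COC[C@H]2COC(=O)[C@]2(O)CCl)cc1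
F9 | step 9 | primary hydroxy amide: 2-(chloromethyl)-2,4-dihydroxy-N-methoxy-3-{[(4-methoxyphenyl)methoxy]methyl}-N-methylbutanamide | OC[C@H](COCc1ccc(OC)cc1)[C@@](O)(CCl)C(=O)N(C)OC
F10 | step 9 | aldehyde amide: 2-(chloromethyl)-3-formyl-2-hydroxy-N-methoxy-4-[(4-methoxyphenyl)methoxy]-N-methylbutanamide | O=C[C@H](COCc1ccc(OC)cc1)[C@@](O)(CCl)C(=O)N(C)OC
F11 | step 19 | primary alcohol lactone (29 without the PMB group) | C/C(=C/[C@@H](O[Si](C)(C)C(C)(C)C)C/C(C)=C/I)C[C@H]1OC(=O)[C@](O)(CCl)[C@H]1CO
F12 | step 19 | triethylsilyl ether of F11 | C/C(=C/[C@@H](O[Si](C)(C)C(C)(C)C)C/C(C)=C/I)C[C@H]1OC(=O)[C@](O)(CCl)[C@H]1CO[Si](CC)(CC)CC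
F13 | step 19 | open-chain O8-hydroxy C6-triethylsilyl ether N-methoxy-N-methylamide (not isolated) | O[C@H](C/C(C)=C\[C@@H](O[Si](C)(C)C(C)(C)C)C/C(C)=C/I)[C@H](CO[Si](CC)(CC)CC)[C@@](O)(CCl)C(=O)N(C)OC
F14 | step 19 | O8-acetate of F13 | CC(=O)O[C@H](C/C(C)=C\[C@@H](O[Si](C)(C)C(C)(C)C)C/C(C)=C/I)[C@H](CO[Si](CC)(CC)CC)[C@@](O)(CCl)C(=O)N(C)OC
F15 | step 20 | 6S alcohol (C6 epimer of 34) | CC(=O)O[C@@H]1C/C(C)=C\[C@@H](O[Si](C)(C)C(C)(C)C)C/C(C)=C/[C@H](O)[C@@H]1[C@@](O)(CCl)C(=O)N(C)OC
F16 | step 20 | macrocyclic C6 enone | CC(=O)O[C@@H]1C/C(C)=C\[C@@H](O[Si](C)(C)C(C)(C)C)C/C(C)=C/C(=O)[C@@H]1[C@@](O)(CCl)C(=O)N(C)OC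
A1 | alternative 1 | ten-membered dienol from the ring contraction (free C6 hydroxyl, C7 1-(triethylsilyloxymethyl)vinyl group, O8 TBS, O2 triisopropylsilyl) | CC(C)(C)[Si](C)(C)O[C@@H]1C/C(C)=C\[C@@H](O[Si](C(C)C)(C(C)C)C(C)C)C/C(C)=C/[C@@H](O)[C@@H]1C(=C)CO[Si](CC)(CC)CC
A2 | alternative 2 | ten-membered C10 enol triflate (O2 PMB, O8 methoxymethyl, C11/C13 acetonide, 12,6-lactone) | COCO[C@@H]1C/C(OS(=O)(=O)C(F)(F)F)=C\[C@@H](OCc3ccc(OC)cc3)C/C(C)=C/[C@H]2OC(=O)[C@@]4(OC(C)(C)OC4)[C@@H]21
A3 | alternative 3 | ten-membered C8 alcohol with C7 methyl acrylate side chain (O2 and O6 TBS) | O[C@@H]1C/C(C)=C\[C@@H](O[Si](C)(C)C(C)(C)C)C/C(C)=C/[C@@H](O[Si](C)(C)C(C)(C)C)[C@@H]1C(=C)C(=O)OC
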